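Two final amounts and one verdict between them are asked, and I turn the verdict round first: what would blue need in order to beat ochre?

| setting | Friday's | Thursday's | blue | ochre |
|---|---|---|---|---|
| starting material | 0.034 M | 0.10 M | 0.050 M | 0.050 M |
| free catalyst | 50 µM | 50 µM | 30 µM | 50 µM |
| temperature | −20 °C | −20 °C | −35 °C | −20 °C |
| remark | run made earlier | run made earlier |  |  |
| time |  |  | 10 h | 6.0 h |

| run | time / h | product / % |
|---|---|---|
| Friday's | 0.250 | 1.6 |
| Friday's | 0.417 | 0 |
| Friday's | 0.667 | 6.4 |
| Friday's | 1.00 | 5.6 |
| Friday's | 1.50 | 8.1 |
| Friday's | 2.50 | 13.6 |
| Friday's | 4.00 | 18.9 |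
| Thursday's | 0.200 | 0.3 |
| Thursday's | 0.500 | 2.0 |
| Thursday's | 1.00 | 5.3 |
| Thursday's | 1.50 | 3.9 |
| Thursday's | 2.00 | 4.8 |
| Thursday's | 3.00 | 6.2 |
| Thursday's | 4.00 | 11.2 |

(scatter of a reading: 1 percentage point)

- the flask that ends with the higher amount of product, in percent of the starting material charged, or "neither" when 2 percentage points or less lies between them (blue / ochre / neither)
- final product, as a percentage of the starting material charged, in blue
- final product, as a percentage of the starting material charged, in ochre

- reactions considered so far: starting material + free catalyst -> catalyst intermediate A; catalyst intermediate A <-> catalyst intermediate B; catalyst intermediate B <-> free catalyst + product; free catalyst -> spent catalyst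
- the earlier runs do not show what temperature does; that part of a forecast is a guess
- no earlier run changes the charge of free catalyst; that part of a forecast is a guess

Both flasks hold the same charge of starting material, and catalyst times hours, blue over ochre, comes to 1.00. So if product follows catalyst-hours, which is a guess because no earlier run changes the catalyst, blue needs cooling from −20 °C to −35 °C to speed the turnover in order to lead by more than 2 percentage points. I expect cooling to slow it, though that too is a guess, so I commit to ochre and reckon ochre's figure.

The last two readings of each run give mean rates at mid-course amounts of starting material, read with their scatter: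

Friday's: r = 1.70 mM/h at A = 30.6 mM

Thursday's: r = 2.49 mM/h at A = 95.0 mM

With r = k·c·A/(K+A), where c is the catalyst charged and A the starting material:

K = 26.7 mM, k = 63.7 /h

Here K is the half-saturation amount and k is the top turnover rate, product per catalyst per hour. I put ochre's first answer back in and go round once:

r = 2.08 mM/h, so mid-course A = 43.8 mM, r = 1.98 mM/h, product 23.7 %

The forecast gives ochre, with 4.5 % in blue and 20 % in ochre, and says: “The temperature and catalyst scaling are guesses, but ochre should win.” The flasks give ochre, with 5.06 % in blue and 23.2 % in ochre.

    starting material + free catalyst → catalyst intermediate A (k = 155 /M/min, Ea = 37.0 kJ/mol)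
    catalyst intermediate A ⇌ catalyst intermediate B (K = 0.490, k = 3.49 /min, Ea = 58.0 kJ/mol, ΔH = −10.0 kJ/mol)
    catalyst intermediate B ⇌ free catalyst + product (K = 0.0195 M, k = 3.10 /min, Ea = 61.0 kJ/mol, ΔH = −10.0 kJ/mol)
    free catalyst → spent catalyst (k = 9.51 × 10⁻⁷ /min, Ea = 99.0 kJ/mol)
    (constants at −20 °C)

In ochre at 2.83 h, free catalyst has a half-life of 0.10 min by its uptake of starting material and catalyst intermediate A one of 0.20 min by its forward step, both far shorter than the run's 6.0 h, while catalyst intermediate A, the resting state, holds 66.8 % of the catalyst at 3.00 h and 66.0 % at 6.00 h. Ochre's mean turnover per catalyst charged, 38.6 /h, lies below the k read from the runs.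

For a flask like ochre with 0.020 M of starting material, the same k and K, going round once, give:

r = 1.36 mM/h, mid-course A = 15.9 mM, product 35.7 %

That flask gives 44.5 %, so the reckoning stands 8.8 points low there.

(The runs were generated by integration with made-up constants, and the scatter is random.)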